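I decide to freeze two things in this flask, the rate at which reagent crosses out of the second phase and the substrate it meets, and to reckon from one ratio of two times.

substrate 0.18 M; reagent in the second phase 0.270 M; protic impurity 0.0900 M; time 4.0 h; volume of the second phase over the first 2.0

    reagent in the reaction phase + target → over-reacted product (k1 = 1.31 M⁻¹ min⁻¹)
    substrate + target → side product (k2 = 0.255 M⁻¹ min⁻¹)
    substrate + reagent in the reaction phase → target (k3 = 9.15 M⁻¹ min⁻¹)
    target ⇌ isomer of the product (K4 = 1.46, k4 = 9.63 × 10⁻⁴ min⁻¹)
    reagent in the reaction phase ⇌ reagent in the second phase, rate k5*([reagent in the reaction phase] - [reagent in the second phase]/K5) per volume of the first phase (K5 = 11.8, k5 = 0.0662 min⁻¹)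
    reagent in the reaction phase + protic impurity → quenched reagent (k6 = 0.661 M⁻¹ min⁻¹)

- percent here means substrate units held: one side product counts as two
- in the second phase: reagent in the second phase; everything else is in the first
- charges count per volume of the first phase; a concentration in a rate is the amount of a species over the volume of its own phase; every rate counts per litre of the first phase
- run time (flask): 4.0 h

- target at 4.0 h, in percent of the substrate charged
- part of the substrate charged that has reacted at 4.0 h

At the start, with no reagent in the reaction phase yet to push back, the crossing rate is

feed = transfer coefficient × charge ÷ (volume ratio × partition ratio) = 7.57 × 10⁻⁴ M min⁻¹

The first time is how long that feed takes to bring one reagent per substrate charged: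

feed time = 3.96 h

Once across, reagent meets substrate with a half-life of 0.42 min, so crossing is the rate-limiting step. Quenching is slower, at 0.19 h, so nearly all of the early feed makes target.

The second time is the target's lifetime against charged substrate, since its half-life there is shorter than the 12 h of isomerisation:

lifetime = 0.363 h

Target made at the feed rate and lost within that lifetime stands at a fraction of the charge:

standing target = lifetime ÷ feed time = 9.17%

Each target lost takes a substrate with it, so on this estimate two substrates go per reagent crossed, and the frozen feed reckons to 1.98 h for the charge, within the run. That estimate holds the feed at its starting value. There I stop, with no finer figure for either answer.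

The forecast goes further and gives 14.6% and 95.1%, starting from the judgement that “Transfer is therefore slow”. Its target lies above my standing value.

The simulation gives 14.5% and 94.9%, so both forecast values hold within their margins. A run would part from the forecast's reacted part if the recipe changed: that answer has moved by 5 points at 0.236 M of reagent in the second phase. Target reads 8.23% at 1.00 h, near the standing value, but the 14.5% of the asked time stands above that value, which was reckoned with substrate frozen at its charge.

In the neighbour charged with 0.72 M of substrate, the same reckoning gives a standing target of 0.573%. That flask gives 0.444%, with 35.4% reacted.

The numbers are those of an exercise, and the outcome is calculated.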